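**Plan**
- Retrosynthesis: the lower-unit C4–OH goes back to a C4 ketone and its C3–OH to an enol-silane oxidation. The ring D C1′–C2 bond of the lower unit is then cut to an aryl metal plus 7-(benzyloxy)chromone. The upper C4–C2′ (ring D) bond is cut to a flavan-4-yl cation plus 5-bromopyrogallol, and the upper unit is dismantled like the lower one.
- Enabling feature: in ring C of the lower unit, C4 bears oxygen two atoms away from C2. At the ketone level O1–C2=C3–C4=O is a chromone, so C2 is the β-carbon of a vinylogous ester and accepts ring D carbon C1′ as a nucleophile. The resulting enolate then supplies C3–OH and the ketone supplies C4–OH.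
- Forward order: chromone + aryl → upper dihydroflavonol → 3,4-diol → C4 cation + bromopyrogallol (ring D attached, Br left at C1′) → benzylation → conjugate arylation of a second chromone → C3 hydroxylation → debenzylation → C4 reduction.
- Stereochemistry: both C2 centres come from the (S)-BINAP complex of [RhCl(C2H4)2]2, and both C3 centres from DMDO attack anti to the 2-aryl group. Upper C4 comes from arene attack anti to 3-OH, and lower C4 from hydride delivery giving the equatorial OH.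

Key step: step 8

Remark: 5-bromobenzene-1,2,3-triol is treated as a catalogue compound (otherwise one BBr3 demethylation from 5-bromo-1,2,3-trimethoxybenzene); α and β refer to the usual flavan drawing, in which both 2-aryl groups of the target are α.

**Route**

Step 1
Reactants: 1 7-hydroxy-4H-chromen-4-one
Product: 2 7-(benzyloxy)-4H-chromen-4-one
Conditions: BnBr, K2CO3, DMF, 50 °C
Reagents that add atoms: benzyl bromide BrCc1ccccc1
Why: Williamson etherification of the acidic 7-phenol (a vinylogous acid) under mild carbonate conditions that leave the pyranone ring closed; no stereocentre is involved.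

Step 2
Reactants: 3 5-bromobenzene-1,2,3-triol
Product: 4 5-bromo-1,2,3-tris(benzyloxy)benzene
Conditions: BnBr (3.5 equiv), K2CO3, DMF, 60 °C, argon
Reagents that add atoms: benzyl bromide BrCc1ccccc1
Why: threefold Williamson etherification, run under argon because pyrogallol phenolates are air-sensitive; no stereocentre is involved.

Step 3
Reactants: 4 5-bromo-1,2,3-tris(benzyloxy)benzene (1.5 equiv); 2 7-(benzyloxy)-4H-chromen-4-one
Product: 7 (2S)-7-(benzyloxy)-2-[3,4,5-tris(benzyloxy)phenyl]-4-(trimethylsilyloxy)-2H-chromene, via aryllithium 5 (not isolated), via arylzinc chloride 6 (not isolated)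
Conditions: n-BuLi, THF, −78 °C; ZnCl2, −78 → 0 °C; then 2, [RhCl(C2H4)2]2 (2.5 mol %), (S)-BINAP (5.5 mol %), Me3SiCl, THF, 20 °C; pentane, filtration, used crude
Reagents that add atoms: chlorotrimethylsilane C[Si](C)(C)Cl; for the intermediates only: n-butyllithium [Li]CCCC (Li of 5) and zinc chloride Cl[Zn]Cl (ZnCl of 6)
Why: rhodium-catalysed asymmetric 1,4-addition of an arylzinc chloride to the chromone with silyl trapping of the rhodium enolate (Hayashi–Miyaura type), in which (S)-BINAP should set C2 as S by the same facial sense that gives (S)-3-arylcyclohexanones, and the enol silane cannot racemise by retro-oxa-Michael opening.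

Step 4
Reactants: 7 (2S)-7-(benzyloxy)-2-[3,4,5-tris(benzyloxy)phenyl]-4-(trimethylsilyloxy)-2H-chromene
Product: 9 (2R,3R)-7-(benzyloxy)-3-hydroxy-2-[3,4,5-tris(benzyloxy)phenyl]chroman-4-one, via siloxy epoxide 8 (not isolated)
Conditions: DMDO (acetone), CH2Cl2, −78 → −20 °C; then AcOH, THF/H2O, 0 °C
Reagents that add atoms: dimethyldioxirane CC1(C)OO1
Why: Rubottom oxidation, in which DMDO should epoxidise the C3=C4 enol silane on the face anti to the C2 aryl group and mild aqueous acid opens the siloxy epoxide to the 2,3-trans α-hydroxy ketone, setting C3 (the product is tetra-O-benzyl-dihydrorobinetin, whose configuration can be checked against material from the natural flavanonol).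

Step 5
Reactants: 9 (2R,3R)-7-(benzyloxy)-3-hydroxy-2-[3,4,5-tris(benzyloxy)phenyl]chroman-4-one
Product: 10 (2R,3S,4R)-7-(benzyloxy)-2-[3,4,5-tris(benzyloxy)phenyl]chromane-3,4-diol
Conditions: NaBH4, THF/MeOH, 0 °C
Reagents that add atoms: none
Why: borohydride reduction of the aryl ketone should give mainly the 3,4-trans diol by hydride delivery that places the new OH equatorial; the C4 configuration is of no consequence because C4 is ionised in step 6.

Step 6
Reactants: 10 (2R,3S,4R)-7-(benzyloxy)-2-[3,4,5-tris(benzyloxy)phenyl]chromane-3,4-diol; 3 5-bromobenzene-1,2,3-triol (5 equiv)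
Product: 12 (2R,3S,4S)-7-(benzyloxy)-4-(6-bromo-2,3,4-trihydroxyphenyl)-2-[3,4,5-tris(benzyloxy)phenyl]chroman-3-ol, via C4 benzylic cation 11 (not isolated)
Conditions: BF3·OEt2 (0.5 equiv), dioxane/CH2Cl2, 0 °C → rt, argon
Reagents that add atoms: none
Why: dehydrative Friedel–Crafts alkylation, in which the 4-OH of 10 leaves as water to give the C4 cation (stabilised by O1 and the 7-oxygen of ring A) that attacks the only free position type of symmetric 3 (ortho and para to OH, next to Br), with the arene expected to enter anti to the 3-OH to give the 3,4-trans (4α, 4S) adduct as is usual for 2,3-trans flavan-4-yl cations.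

Step 7
Reactants: 12 (2R,3S,4S)-7-(benzyloxy)-4-(6-bromo-2,3,4-trihydroxyphenyl)-2-[3,4,5-tris(benzyloxy)phenyl]chroman-3-ol
Product: 13 (2R,3S,4S)-3,7-bis(benzyloxy)-4-[6-bromo-2,3,4-tris(benzyloxy)phenyl]-2-[3,4,5-tris(benzyloxy)phenyl]chromane
Conditions: NaH, BnBr, Bu4NI (cat.), DMF, 0 °C → rt, argon
Reagents that add atoms: benzyl bromide BrCc1ccccc1
Why: exhaustive Williamson benzylation of the three phenols and the secondary 3-OH removes every acidic proton before metalation and touches no stereocentre.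

Step 8
Reactants: 13 (2R,3S,4S)-3,7-bis(benzyloxy)-4-[6-bromo-2,3,4-tris(benzyloxy)phenyl]-2-[3,4,5-tris(benzyloxy)phenyl]chromane; 2 7-(benzyloxy)-4H-chromen-4-one (2 equiv)
Product: 16 (2S)-7-(benzyloxy)-4-(trimethylsilyloxy)-2-{3,4,5-tris(benzyloxy)-2-[(2R,3S,4S)-3,7-bis(benzyloxy)-2-(3,4,5-tris(benzyloxy)phenyl)chroman-4-yl]phenyl}-2H-chromene, via aryllithium 14 (not isolated), via arylzinc chloride 15 (not isolated)
Conditions: n-BuLi (1.05 equiv), THF, −78 °C; ZnCl2, −78 → 0 °C; then 2, [RhCl(C2H4)2]2 (5 mol %), (S)-BINAP (11 mol %), Me3SiCl (2 equiv), THF, 20 → 40 °C; pentane, filtration through basic alumina, used crude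
Reagents that add atoms: chlorotrimethylsilane C[Si](C)(C)Cl; for the intermediates only: n-butyllithium [Li]CCCC (Li of 14) and zinc chloride Cl[Zn]Cl (ZnCl of 15)
Why: Bromine–lithium exchange and transmetalation give arylzinc chloride 15, whose aryl group passes to monovalent rhodium; the chromone C2=C3 bond inserts into the Rh–aryl bond with the aryl going to C2, and Me3SiCl silylates the oxa-π-allyl rhodium enolate to release enol silane 16 and return Rh–Cl. The closest known reaction type is the rhodium/BINAP-catalysed asymmetric 1,4-addition of arylzinc chlorides with Me3SiCl to 4-quinolones and 2,3-dihydro-4-pyridones, together with rhodium-catalysed 1,4-arylation of chromones by arylboron reagents (Hayashi–Miyaura type). No ring is closed; ring D carbon C1′ is joined to C2 of an intact benzopyranone. The new stereocentre C2 is set by the ligand: (S)-BINAP should expose the chromone face that gives (2S)-16, the arrangement of natural flavanones, while the stereocentres already present in the aryl partner make this a double diastereoselection in which the catalyst is expected to dominate. The step needs 1,4- over 1,2-addition (secured by the soft rhodium aryl), preservation of C2 (secured by silyl trapping, which closes off the retro-oxa-Michael ring opening available to a free flavanone enolate) and clean exchange at bromine (secured by −78 °C and the absence of acidic protons after step 7); the bulk of the ortho flavanyl group is the main concern. The enol silane carries the regiodefined C3=C4 bond through which C3–OH and C4–OH are then installed.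

Step 9
Reactants: 16 (2S)-7-(benzyloxy)-4-(trimethylsilyloxy)-2-{3,4,5-tris(benzyloxy)-2-[(2R,3S,4S)-3,7-bis(benzyloxy)-2-(3,4,5-tris(benzyloxy)phenyl)chroman-4-yl]phenyl}-2H-chromene
Product: 18 (2R,3R)-7-(benzyloxy)-3-hydroxy-2-{3,4,5-tris(benzyloxy)-2-[(2R,3S,4S)-3,7-bis(benzyloxy)-2-(3,4,5-tris(benzyloxy)phenyl)chroman-4-yl]phenyl}chroman-4-one, via siloxy epoxide 17 (not isolated)
Conditions: DMDO (acetone), CH2Cl2, −78 → −20 °C; then AcOH, THF/H2O, 0 °C
Reagents that add atoms: dimethyldioxirane CC1(C)OO1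
Why: Rubottom oxidation as in step 4, the very large C2 aryl group directing DMDO to the opposite face of the electron-rich enol silane (which reacts far faster than the aryl ethers) so that C3–OH should emerge trans to C2 (3R).

Step 10
Reactants: 18 (2R,3R)-7-(benzyloxy)-3-hydroxy-2-{3,4,5-tris(benzyloxy)-2-[(2R,3S,4S)-3,7-bis(benzyloxy)-2-(3,4,5-tris(benzyloxy)phenyl)chroman-4-yl]phenyl}chroman-4-one
Product: 19 (2R,3R)-3,7-dihydroxy-2-{3,4,5-trihydroxy-2-[(2R,3S,4S)-3,7-dihydroxy-2-(3,4,5-trihydroxyphenyl)chroman-4-yl]phenyl}chroman-4-one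
Conditions: H2 (1 atm), Pd(OH)2/C, THF/MeOH, rt
Reagents that add atoms: none
Why: catalytic hydrogenolysis of all nine benzyl ethers under neutral conditions, under which the electron-rich aryl ketone, the diarylmethine C–C bond and the benzylic ring C–O bonds of flavanoids are normally retained; it is placed before the reduction so that no benzylic C4–OH is exposed to the catalyst.

Step 11
Reactants: 19 (2R,3R)-3,7-dihydroxy-2-{3,4,5-trihydroxy-2-[(2R,3S,4S)-3,7-dihydroxy-2-(3,4,5-trihydroxyphenyl)chroman-4-yl]phenyl}chroman-4-one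
Product: 20 (2R,3S,4R)-2-{3,4,5-trihydroxy-2-[(2R,3S,4S)-3,7-dihydroxy-2-(3,4,5-trihydroxyphenyl)chroman-4-yl]phenyl}chromane-3,4,7-triol
Conditions: NaBH4, degassed EtOH/H2O, 0 °C, argon; AcOH to pH 6; Sephadex LH-20
Reagents that add atoms: none
Why: borohydride reduction of a free 2,3-trans-dihydroflavonol, which for this class should deliver hydride so that the new 4-OH is equatorial and trans to 3-OH (4R); the near-neutral work-up avoids ionisation of the product at C4.

**Compound list**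
1 | 7-hydroxy-4H-chromen-4-one | O=c1ccoc2cc(O)ccc12 | starting material
2 | 7-(benzyloxy)-4H-chromen-4-one | O=c1ccoc2cc(OCc3ccccc3)ccc12 | intermediate
3 | 5-bromobenzene-1,2,3-triol | Oc1cc(Br)cc(O)c1O | starting material
4 | 5-bromo-1,2,3-tris(benzyloxy)benzene | Brc1cc(OCc2ccccc2)c(OCc2ccccc2)c(OCc2ccccc2)c1 | intermediate
5 | [3,4,5-tris(benzyloxy)phenyl]lithium | [Li]c1cc(OCc2ccccc2)c(OCc2ccccc2)c(OCc2ccccc2)c1 | intermediate
6 | chlorido[3,4,5-tris(benzyloxy)phenyl]zinc | Cl[Zn]c1cc(OCc2ccccc2)c(OCc2ccccc2)c(OCc2ccccc2)c1 | intermediate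
7 | (2S)-7-(benzyloxy)-2-[3,4,5-tris(benzyloxy)phenyl]-4-(trimethylsilyloxy)-2H-chromene | C(c1ccccc1)Oc1ccc2c(c1)O[C@H](c1cc(OCc3ccccc3)c(OCc3ccccc3)c(OCc3ccccc3)c1)C=C2O[Si](C)(C)C | intermediate
8 | 3,4-epoxide of 7 on the face anti to the 2-aryl group (4-trimethylsilyloxy-3,4-epoxychromane) | C(c1ccccc1)Oc1ccc2c(c1)O[C@H](c1cc(OCc3ccccc3)c(OCc3ccccc3)c(OCc3ccccc3)c1)[C@H]3O[C@@]23O[Si](C)(C)C | intermediate
9 | (2R,3R)-7-(benzyloxy)-3-hydroxy-2-[3,4,5-tris(benzyloxy)phenyl]chroman-4-one | C(c1ccccc1)Oc1ccc2c(c1)O[C@H](c1cc(OCc3ccccc3)c(OCc3ccccc3)c(OCc3ccccc3)c1)[C@@H](O)C2=O | intermediate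
10 | (2R,3S,4R)-7-(benzyloxy)-2-[3,4,5-tris(benzyloxy)phenyl]chromane-3,4-diol | C(c1ccccc1)Oc1ccc2c(c1)O[C@H](c1cc(OCc3ccccc3)c(OCc3ccccc3)c(OCc3ccccc3)c1)[C@@H](O)[C@@H]2O | intermediate
11 | (2R,3S)-7-(benzyloxy)-3-hydroxy-2-[3,4,5-tris(benzyloxy)phenyl]chroman-4-ylium (C4 benzylic cation) | C(c1ccccc1)Oc1ccc2c(c1)O[C@H](c1cc(OCc3ccccc3)c(OCc3ccccc3)c(OCc3ccccc3)c1)[C@@H](O)[CH+]2 | intermediate
12 | (2R,3S,4S)-7-(benzyloxy)-4-(6-bromo-2,3,4-trihydroxyphenyl)-2-[3,4,5-tris(benzyloxy)phenyl]chroman-3-ol | C(c1ccccc1)Oc1ccc2c(c1)O[C@H](c1cc(OCc3ccccc3)c(OCc3ccccc3)c(OCc3ccccc3)c1)[C@@H](O)[C@@H]2c1c(Br)cc(O)c(O)c1O | intermediate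
13 | (2R,3S,4S)-3,7-bis(benzyloxy)-4-[6-bromo-2,3,4-tris(benzyloxy)phenyl]-2-[3,4,5-tris(benzyloxy)phenyl]chromane | C(c1ccccc1)Oc1ccc2c(c1)O[C@H](c1cc(OCc3ccccc3)c(OCc3ccccc3)c(OCc3ccccc3)c1)[C@@H](OCc1ccccc1)[C@@H]2c1c(Br)cc(OCc3ccccc3)c(OCc3ccccc3)c1OCc1ccccc1 | intermediate
14 | aryllithium from 13 (Li in place of Br; 2R,3S,4S) | C(c1ccccc1)Oc1ccc2c(c1)O[C@H](c1cc(OCc3ccccc3)c(OCc3ccccc3)c(OCc3ccccc3)c1)[C@@H](OCc1ccccc1)[C@@H]2c1c([Li])cc(OCc3ccccc3)c(OCc3ccccc3)c1OCc1ccccc1 | intermediate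
15 | arylzinc chloride from 13 (ZnCl in place of Br; 2R,3S,4S) | C(c1ccccc1)Oc1ccc2c(c1)O[C@H](c1cc(OCc3ccccc3)c(OCc3ccccc3)c(OCc3ccccc3)c1)[C@@H](OCc1ccccc1)[C@@H]2c1c([Zn]Cl)cc(OCc3ccccc3)c(OCc3ccccc3)c1OCc1ccccc1 | intermediate
16 | (2S)-7-(benzyloxy)-4-(trimethylsilyloxy)-2-{3,4,5-tris(benzyloxy)-2-[(2R,3S,4S)-3,7-bis(benzyloxy)-2-(3,4,5-tris(benzyloxy)phenyl)chroman-4-yl]phenyl}-2H-chromene | C(c1ccccc1)Oc1ccc2c(c1)O[C@H](c1cc(OCc3ccccc3)c(OCc3ccccc3)c(OCc3ccccc3)c1)[C@@H](OCc1ccccc1)[C@@H]2c1c([C@H]3Oc4cc(OCc5ccccc5)ccc4C(O[Si](C)(C)C)=C3)cc(OCc3ccccc3)c(OCc3ccccc3)c1OCc1ccccc1 | intermediate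
17 | 3,4-epoxide of 16 on the face anti to the 2-aryl group (siloxy epoxide) | C(c1ccccc1)Oc1ccc2c(c1)O[C@H](c1cc(OCc3ccccc3)c(OCc3ccccc3)c(OCc3ccccc3)c1)[C@@H](OCc1ccccc1)[C@@H]2c1c([C@H]3Oc4cc(OCc5ccccc5)ccc4[C@]5(O[Si](C)(C)C)O[C@H]35)cc(OCc3ccccc3)c(OCc3ccccc3)c1OCc1ccccc1 | intermediate
18 | (2R,3R)-7-(benzyloxy)-3-hydroxy-2-{3,4,5-tris(benzyloxy)-2-[(2R,3S,4S)-3,7-bis(benzyloxy)-2-(3,4,5-tris(benzyloxy)phenyl)chroman-4-yl]phenyl}chroman-4-one | C(c1ccccc1)Oc1ccc2c(c1)O[C@H](c1cc(OCc3ccccc3)c(OCc3ccccc3)c(OCc3ccccc3)c1)[C@@H](OCc1ccccc1)[C@@H]2c1c([C@H]3Oc4cc(OCc5ccccc5)ccc4C(=O)[C@@H]3O)cc(OCc3ccccc3)c(OCc3ccccc3)c1OCc1ccccc1 | intermediate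
19 | (2R,3R)-3,7-dihydroxy-2-{3,4,5-trihydroxy-2-[(2R,3S,4S)-3,7-dihydroxy-2-(3,4,5-trihydroxyphenyl)chroman-4-yl]phenyl}chroman-4-one | Oc1ccc2c(c1)O[C@H](c1cc(O)c(O)c(O)c1)[C@@H](O)[C@@H]2c1c([C@H]3Oc4cc(O)ccc4C(=O)[C@@H]3O)cc(O)c(O)c1O | intermediate
20 | (2R,3S,4R)-2-{3,4,5-trihydroxy-2-[(2R,3S,4S)-3,7-dihydroxy-2-(3,4,5-trihydroxyphenyl)chroman-4-yl]phenyl}chromane-3,4,7-triol | Oc1ccc2c(c1)O[C@H](c1cc(O)c(O)c(O)c1)[C@@H](O)[C@@H]2c1c([C@H]2Oc3cc(O)ccc3[C@@H](O)[C@@H]2O)cc(O)c(O)c1O | target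

**Totals**
Total step count: 11. Longest linear sequence: 10 steps (steps 2 to 11, from 5-bromobenzene-1,2,3-triol).

**Steps most likely to fail**

1. Step 8. The ortho flavanyl group may slow aryl transfer to rhodium and insertion of the chromone, so that protonation of the arylzinc species to the debrominated arene takes over. A mismatch between ligand and the chiral aryl partner may also erode facial selectivity at C2.
Fallback: set out from 13, convert it into aryllithium 14 as in step 8, and quench this with N,N-dimethylformamide to give 3,4,5-tris(benzyloxy)-2-[(2R,3S,4S)-3,7-bis(benzyloxy)-2-(3,4,5-tris(benzyloxy)phenyl)chroman-4-yl]benzaldehyde F1. Claisen–Schmidt condensation with commercial 1-[4-(benzyloxy)-2-hydroxyphenyl]ethanone (CC(=O)c1ccc(OCc2ccccc2)cc1O; KOH, EtOH/THF) should give the (E)-2′-hydroxychalcone F2. Intramolecular oxa-Michael closure (NaOAc, EtOH, reflux) should give the flavanone as two C2 epimers, which are diastereomers and separable. The (2S)-flavanone F3 is kept, and the other epimer is returned to F2 by base-induced ring opening and recycled. Soft enolisation of F3 (Me3SiOTf, Et3N, CH2Cl2, 0 °C) rejoins the route at 16. Here the ring D–C2 bond comes from the formylation and ring C from O1–C2 closure.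

2. Step 6. The cation may be attacked from both faces, losing 3,4-trans selectivity, and it may be captured by ring A of a second flavan molecule (oligomerisation), because the brominated pyrogallol is only a moderate nucleophile.
Fallback: set out from 10 and acetylate both hydroxyls (Ac2O, pyridine, DMAP) to (2R,3R,4R)-7-(benzyloxy)-2-[3,4,5-tris(benzyloxy)phenyl]chromane-3,4-diyl diacetate F4. Ionisation with BF3·OEt2 in CH2Cl2 in the presence of 3 should then run through a cis-fused 1,3-dioxolan-2-ylium ion spanning C3 and C4. This ion blocks the β face, tempers the cation and forces the arene in trans, giving (2R,3S,4S)-7-(benzyloxy)-4-(6-bromo-2,3,4-trihydroxyphenyl)-2-[3,4,5-tris(benzyloxy)phenyl]chroman-3-yl acetate F5. Methanolysis (K2CO3, MeOH, argon) rejoins the route at 12.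

3. Step 10. Cleavage of the crowded aliphatic 3-O-benzyl ether may stall, and on the long exposure then needed the aryl ketone may be slowly reduced or a benzylic ring C–O bond opened.
Fallback: set out from 18 and remove the benzyl groups without hydrogen by Lewis-acid dealkylation with a cation scavenger (BCl3, pentamethylbenzene, CH2Cl2, −78 °C; MeOH quench). The benzyl groups are transferred to the scavenger by Friedel–Crafts capture, and the sequence rejoins the route directly at 19. It makes no new compound (F0).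

**Further compounds**
F1 | step 8 | 3,4,5-tris(benzyloxy)-2-[(2R,3S,4S)-3,7-bis(benzyloxy)-2-(3,4,5-tris(benzyloxy)phenyl)chroman-4-yl]benzaldehyde | C(c1ccccc1)Oc1ccc2c(c1)O[C@H](c1cc(OCc3ccccc3)c(OCc3ccccc3)c(OCc3ccccc3)c1)[C@@H](OCc1ccccc1)[C@@H]2c1c(C=O)cc(OCc3ccccc3)c(OCc3ccccc3)c1OCc1ccccc1
F2 | step 8 | (E)-1-[4-(benzyloxy)-2-hydroxyphenyl]-3-{3,4,5-tris(benzyloxy)-2-[(2R,3S,4S)-3,7-bis(benzyloxy)-2-(3,4,5-tris(benzyloxy)phenyl)chroman-4-yl]phenyl}prop-2-en-1-one | C(c1ccccc1)Oc1ccc2c(c1)O[C@H](c1cc(OCc3ccccc3)c(OCc3ccccc3)c(OCc3ccccc3)c1)[C@@H](OCc1ccccc1)[C@@H]2c1c(/C=C/C(=O)c3ccc(OCc4ccccc4)cc3O)cc(OCc3ccccc3)c(OCc3ccccc3)c1OCc1ccccc1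
F3 | step 8 | (2S)-7-(benzyloxy)-2-{3,4,5-tris(benzyloxy)-2-[(2R,3S,4S)-3,7-bis(benzyloxy)-2-(3,4,5-tris(benzyloxy)phenyl)chroman-4-yl]phenyl}chroman-4-one | C(c1ccccc1)Oc1ccc2c(c1)O[C@H](c1cc(OCc3ccccc3)c(OCc3ccccc3)c(OCc3ccccc3)c1)[C@@H](OCc1ccccc1)[C@@H]2c1c([C@H]3Oc4cc(OCc5ccccc5)ccc4C(=O)C3)cc(OCc3ccccc3)c(OCc3ccccc3)c1OCc1ccccc1
F4 | step 6 | (2R,3R,4R)-7-(benzyloxy)-2-[3,4,5-tris(benzyloxy)phenyl]chromane-3,4-diyl diacetate | C(c1ccccc1)Oc1ccc2c(c1)O[C@H](c1cc(OCc3ccccc3)c(OCc3ccccc3)c(OCc3ccccc3)c1)[C@@H](OC(C)=O)[C@@H]2OC(C)=O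
F5 | step 6 | (2R,3S,4S)-7-(benzyloxy)-4-(6-bromo-2,3,4-trihydroxyphenyl)-2-[3,4,5-tris(benzyloxy)phenyl]chroman-3-yl acetate | C(c1ccccc1)Oc1ccc2c(c1)O[C@H](c1cc(OCc3ccccc3)c(OCc3ccccc3)c(OCc3ccccc3)c1)[C@@H](OC(C)=O)[C@@H]2c1c(Br)cc(O)c(O)c1O
F0 | step 10 | none | none
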